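Slowness may or may not matter in a flask that stalls, so before reckoning the eta run I ask which known numbers its answer hangs on.

| flask | Xa | Xb | Xp | time |
|---|---|---|---|---|
| gamma | 100 mM | 80.0 mM |  |  |
| zeta | 40.0 mM | 20.0 mM |  |  |
| epsilon | 100 mM | 80.0 mM | 50.0 mM |  |
| delta | 50.0 mM | 80.0 mM |  |  |
| eta | 33.0 mM | 160 mM |  | 44 min |

- gamma run (time / min: [Xp] / mM): 7.3: 17.3; 15: 24.5; 22: 26.8; 29: 29.2; 37: 30.1; 44: 30.3
- zeta run (time / min: [Xp] / mM): 7.3: 2.8; 15: 3.8; 22: 4.8; 29: 6.0; 37: 6.0; 44: 7.1
- epsilon run (time / min: [Xp] / mM): 7.3: 66.4; 15: 72.5; 22: 75.3; 29: 76.0; 37: 76.8; 44: 76.7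
- delta run (time / min: [Xp] / mM): 7.3: 9.7; 15: 14.3; 22: 16.6; 29: 18.6; 37: 19.8; 44: 20.5

(each reading ± 0.3 mM)

- Overall: Xa + Xb -> Xp.
- Constant volume, constant temperature.
- "The second partner" is Xb.
- An order is taken over about fifteen percent of the charge, up and down.

1. how the opening rate goes with [Xb] round the charge of the gamma run: the exponent of the rate at two percent of Xa gone to Xp
2. how the opening rate goes with [Xa] round the charge of the gamma run: the exponent of the rate at two percent of Xa gone to Xp (one fixed amount of Xp, the same in the runs compared)
3. Xp in the eta run at 44 min, as a share of the Xa charged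

I start from the delta run, where Xa is the short partner, the limiting reagent, with 50.0 mM against 80.0 mM of Xb. If its Xp climbs exponentially to its last reading, the first reading gives a stall time of 11.4 min. At 44 min that leaves 2.10% of the climb undone. I take the eta run, with twice the [Xb] of the delta run, to be no slower, so the stall time and the order in Xb weigh about 2.10% in the answer. The exact [Xb] weighs little as well: by the overall equation, [Xb] in the eta run stays above 0.127 M, so Xa goes pseudo-first-order.

The number that must be known well is the height of the stall. An error in it passes straight into the answer. The delta run reads 20.5 mM on 50.0 mM of Xa, which gives 41.0%. This is the ceiling share, the Xp at the stall per unit of the short partner charged. The scatter of one reading is 0.600% of that charge. So my own figure for the eta run is 41.0%.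

The forecast stands higher, at 65%, with orders of 0.6 in Xb and 1 in Xa. Its grounds for the share end in these words: “an equilibrium ceiling gives about 70%, so I expect about 65%”.

The flask gives 47.6% in the eta run, 6.6 percentage points above my ceiling share and 17 points below the forecast, with orders of 1.1 in Xb and 1.0 in Xa.

    Xa + Xb → Xp (0.5142 M⁻¹ min⁻¹)
    Xa + Xb → Xq (0.4488 M⁻¹ min⁻¹)
    Xp → L (0.002070 min⁻¹)
    2 Xa → X (0.1524 M⁻¹ min⁻¹)

The route to Xp takes 53.4% of the Xa that reacts with Xb, which is more than the eta run shows. The gamma run, with the same 80.0 mM of Xb as the delta run, reads 30.3 mM at 44 min on 100 mM of Xa, a share of 30.3% of its Xa, below the 41.0% of the delta run.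

(The earlier runs and the new flask are simulated on assumed constants; the scatter is artificial.)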